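The 2,2-dimethyl-2H-pyran ring (O1, C2, C3=C4, C4a, C8a) is the closed valence tautomer of a vinyl ortho-quinone methide. It is therefore cut at C3=C4 and O1–C2 to a salicylaldehyde and an isobutenyl unit. In one operation an amine-catalysed Petasis transfer from 2-methylprop-1-enylboronic acid joins C3 to the formyl carbon C4, amine loss unmasks the quinone methide, and oxa-6π electrocyclisation closes O1–C2. The precursor is 3-prenylphloroglucinaldehyde with two oxygens MOM-capped. Only the hydroxyl between formyl and prenyl is free, which fixes the closure site. The MOM pair then directs metalation of C6 for aroylation, and acid frees the phenols.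

Key step: step 3

Remark: the target has no stereocentre and its ring alkene C3=C4 is cis by ring constraint, so it is achiral and needs no enantiocontrol; chromene numbering (O1, C2 … C8a) is used throughout.

Step 1
Reactants: 1 2,4,6-trihydroxybenzaldehyde; 2 prenyl bromide (1-bromo-3-methylbut-2-ene)
Product: 3 2,4,6-trihydroxy-3-(3-methylbut-2-enyl)benzaldehyde
Conditions: KOH (1.1 equiv), 2 (0.9 equiv), MeOH–H2O, 0 °C to rt
Reagents that add atoms: prenyl bromide 2, CC(C)=CCBr
Why: C-alkylation of an ambident phloroglucinol phenoxide, in which the protic medium shields the oxygens by hydrogen bonding so that the soft allylic bromide should attack ring carbon C3 (equivalent to C5) and tautomerisation restores the arene, while substoichiometric bromide limits double prenylation.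

Step 2
Reactants: 3 2,4,6-trihydroxy-3-(3-methylbut-2-enyl)benzaldehyde; 4 chloromethyl methyl ether (MOMCl)
Product: 5 2-hydroxy-4,6-bis(methoxymethoxy)-3-(3-methylbut-2-enyl)benzaldehyde
Conditions: MOMCl (2.1 equiv), K2CO3 (2.2 equiv), acetone, 0 °C to rt
Reagents that add atoms: chloromethyl methyl ether 4, COCCl
Why: Williamson-type O-alkylation under chelation and steric control, in which the unchelated 4-OH should react first and the unhindered 6-OH second, while the 2-OH wedged between formyl and prenyl stays locked in the O–H···O=C hydrogen bond and remains free.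

Step 3
Reactants: 5 2-hydroxy-4,6-bis(methoxymethoxy)-3-(3-methylbut-2-enyl)benzaldehyde; 6 (2-methylprop-1-enyl)boronic acid; 7 dibenzylamine (catalyst)
Product: 10 5,7-bis(methoxymethoxy)-2,2-dimethyl-8-(3-methylbut-2-enyl)-2H-chromene, via Petasis allylic amine 8 (not isolated), via vinyl o-quinone methide 9 (not isolated)
Conditions: 6 (1.5 equiv), Bn2NH (20 mol %), 1,4-dioxane, 90 °C
Reagents that add atoms: (2-methylprop-1-enyl)boronic acid 6, CC(C)=CB(O)O
Why: Dibenzylamine condenses with the formyl group of 5 to an iminium ion, the free 2-OH binds 6 as a tetracoordinate boronate and delivers its alkenyl carbon intramolecularly to the iminium carbon (C4–C3 bond, amine 8), and at 90 °C the electron-rich aminophenol expels the amine again to give 9, whose oxatriene closes to the aromatic chromene (O1–C2 bond) and returns the catalyst. The closest known reaction type is the amine-catalysed Petasis borono-Mannich/cyclisation of salicylaldehydes with alkenylboronic acids to 2H-chromenes. The single new ring, the six-membered pyran, closes by a thermally allowed disrotatory oxa-6π electrocyclisation of the (Z)-configured 1-oxatriene, driven by rearomatisation. No stereocentre results, since C2 carries two methyl groups, the racemic benzylic centre of 8 is erased on amine loss, and C3=C4 is cis by ring constraint. The step needs site selectivity between the two oxygens ortho to the formyl carbon, and this is secured because only the oxygen next to the prenyl group is a free phenol: the MOM-capped oxygens (ortho and para) can neither bind boron nor become a quinone methide carbonyl. The prenyl alkene and the acetals should be inert under these neutral conditions, and reversible amine re-addition or E/Z isomerisation of 9 only feeds the irreversible ring closure.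

Step 4
Reactants: 10 5,7-bis(methoxymethoxy)-2,2-dimethyl-8-(3-methylbut-2-enyl)-2H-chromene; 11 4-acetoxybenzoyl chloride
Product: 14 4-[5,7-bis(methoxymethoxy)-2,2-dimethyl-8-(3-methylbut-2-enyl)-2H-chromene-6-carbonyl]phenyl acetate, via 6-lithiochromene 12 (not isolated), via 6-chromenylzinc chloride 13 (not isolated)
Conditions: n-BuLi (1.2 equiv), THF, 0 °C; ZnCl2 (1.3 equiv), 0 °C to rt; 11 (1.3 equiv), Pd(PPh3)4 (5 mol %), rt
Reagents that add atoms: 4-acetoxybenzoyl chloride 11, CC(=O)Oc1ccc(C(=O)Cl)cc1
Why: Directed ortho-metalation at C6–H, the only aromatic C–H and flanked by two chelating OMOM groups, followed by Li-to-Zn transmetalation and Negishi acylation, in which the mild arylzinc should take the acid chloride but spare the aryl acetate and the hindered ketone product.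

Step 5
Reactants: 14 4-[5,7-bis(methoxymethoxy)-2,2-dimethyl-8-(3-methylbut-2-enyl)-2H-chromene-6-carbonyl]phenyl acetate
Product: 15 vismiaphenone E, [5,7-dihydroxy-2,2-dimethyl-8-(3-methylbut-2-enyl)-2H-chromen-6-yl](4-hydroxyphenyl)methanone
Conditions: HCl (2 M), MeOH, 40 °C, short contact time
Reagents that add atoms: none
Why: Acid-catalysed acetal exchange should remove both MOM groups (helped by the flanking ketone, whose hydrogen bonds to the freed 5-OH and 7-OH also lower their tendency to add to the prenyl and chromene alkenes), and concurrent acid transesterification should cleave the aryl acetate, so that one mild global deprotection gives achiral 15.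

Compound list
1 | 2,4,6-trihydroxybenzaldehyde | O=Cc1c(O)cc(O)cc1O | starting material
2 | prenyl bromide (1-bromo-3-methylbut-2-ene) | CC(C)=CCBr | starting material
3 | 2,4,6-trihydroxy-3-(3-methylbut-2-enyl)benzaldehyde | O=Cc1c(O)cc(O)c(CC=C(C)C)c1O | intermediate
4 | chloromethyl methyl ether | COCCl | starting material
5 | 2-hydroxy-4,6-bis(methoxymethoxy)-3-(3-methylbut-2-enyl)benzaldehyde | O=Cc1c(OCOC)cc(OCOC)c(CC=C(C)C)c1O | intermediate
6 | (2-methylprop-1-enyl)boronic acid | CC(C)=CB(O)O | starting material
7 | dibenzylamine (catalyst) | C(NCc1ccccc1)c1ccccc1 | starting material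
8 | racemic 2-[1-(dibenzylamino)-3-methylbut-2-enyl]-3,5-bis(methoxymethoxy)-6-(3-methylbut-2-enyl)phenol (not isolated) | CC(C)=CCc1c(O)c(C(C=C(C)C)N(Cc2ccccc2)Cc2ccccc2)c(OCOC)cc1OCOC | intermediate
9 | (6Z)-3,5-bis(methoxymethoxy)-6-(3-methylbut-2-enylidene)-2-(3-methylbut-2-enyl)cyclohexa-2,4-dien-1-one (not isolated) | CC(C)=CCC1=C(OCOC)C=C(OCOC)/C(=C/C=C(C)C)C1=O | intermediate
10 | 5,7-bis(methoxymethoxy)-2,2-dimethyl-8-(3-methylbut-2-enyl)-2H-chromene | CC(C)=CCc1c(OCOC)cc(OCOC)c2c1OC(C)(C)C=C2 | intermediate
11 | 4-acetoxybenzoyl chloride | CC(=O)Oc1ccc(C(=O)Cl)cc1 | starting material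
12 | 6-lithio-5,7-bis(methoxymethoxy)-2,2-dimethyl-8-(3-methylbut-2-enyl)-2H-chromene (not isolated) | CC(C)=CCc1c(OCOC)c([Li])c(OCOC)c2c1OC(C)(C)C=C2 | intermediate
13 | [5,7-bis(methoxymethoxy)-2,2-dimethyl-8-(3-methylbut-2-enyl)-2H-chromen-6-yl]zinc chloride (not isolated) | CC(C)=CCc1c(OCOC)c([Zn]Cl)c(OCOC)c2c1OC(C)(C)C=C2 | intermediate
14 | 4-[5,7-bis(methoxymethoxy)-2,2-dimethyl-8-(3-methylbut-2-enyl)-2H-chromene-6-carbonyl]phenyl acetate | CC(C)=CCc1c(OCOC)c(C(=O)c2ccc(OC(C)=O)cc2)c(OCOC)c2c1OC(C)(C)C=C2 | intermediate
15 | vismiaphenone E | CC(C)=CCc1c(O)c(C(=O)c2ccc(O)cc2)c(O)c2c1OC(C)(C)C=C2 | target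

Total step count: 5. Longest linear sequence: 5 steps (1 → 3 → 5 → 10 → 14 → 15).

Steps most likely to fail

Step 3. The borono-Mannich stage may stall. Iminium formation is slow at a formyl group flanked by two ortho oxygens on a very electron-rich ring, and protodeboronation of the alkenylboronic acid can outrun alkenyl transfer. The fallback sets out from 5 and comes back at 10, making the C4–C3 bond with a hard nucleophile. Excess 2-methylprop-1-enylmagnesium bromide (THF, −78 to 0 °C, the first equivalent being consumed by the phenol) should add to the aldehyde. This should give racemic 2-(1-hydroxy-3-methylbut-2-enyl)-3,5-bis(methoxymethoxy)-6-(3-methylbut-2-enyl)phenol F1. Gentle dehydration of this o-hydroxybenzyl alcohol (silica gel or catalytic PPTS, toluene, 60–80 °C) should pass through the same quinone methide 9 and close to 10.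

Step 2. Discrimination between the two formyl-flanking hydroxyls may be poor, and exhaustive alkylation may compete. The free phenol would then end up on the wrong side of the formyl group. The fallback sets out from 1 and comes back at 5, placing the prenyl group after a protection that has no site issue.
- Bis-MOM protection of symmetric 1 (MOMCl, K2CO3, acetone) should give 2-hydroxy-4,6-bis(methoxymethoxy)benzaldehyde F2.
- Phenol-directed iodination at the less crowded position ortho to the free OH (NIS, CH2Cl2, 0 °C) should give 2-hydroxy-3-iodo-4,6-bis(methoxymethoxy)benzaldehyde F3.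
- Stille coupling with tributyl(3-methylbut-2-enyl)stannane (Pd(PPh3)4, DMF, 90 °C) should deliver 5.

Step 4. Deprotonation at the benzylic and allylic CH2 of the prenyl chain may compete with ring metalation, and acyl transfer to the di-ortho-substituted arylzinc may be sluggish. The fallback sets out from 10 and comes back at 14, replacing deprotonation by halogen–metal exchange and acylation by addition and oxidation.
- Bromination of the only free position of the trioxygenated ring (NBS, 1.0 equiv, CH2Cl2, −78 to −20 °C) should give 6-bromo-5,7-bis(methoxymethoxy)-2,2-dimethyl-8-(3-methylbut-2-enyl)-2H-chromene F4.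
- Br/Li exchange (n-BuLi, THF, −78 °C) should give 12 without any acid–base competition.
- Addition of 12 to 4-acetoxybenzaldehyde at −78 °C with a cold aqueous quench should give racemic 4-{[5,7-bis(methoxymethoxy)-2,2-dimethyl-8-(3-methylbut-2-enyl)-2H-chromen-6-yl](hydroxy)methyl}phenyl acetate F5.
- Dess–Martin oxidation (NaHCO3, CH2Cl2) should give 14.

Further compounds
F1 | step 3 | racemic 2-(1-hydroxy-3-methylbut-2-enyl)-3,5-bis(methoxymethoxy)-6-(3-methylbut-2-enyl)phenol | CC(C)=CCc1c(O)c(C(O)C=C(C)C)c(OCOC)cc1OCOC
F2 | step 2 | 2-hydroxy-4,6-bis(methoxymethoxy)benzaldehyde | O=Cc1c(O)cc(OCOC)cc1OCOC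
F3 | step 2 | 2-hydroxy-3-iodo-4,6-bis(methoxymethoxy)benzaldehyde | O=Cc1c(O)c(I)c(OCOC)cc1OCOC
F4 | step 4 | 6-bromo-5,7-bis(methoxymethoxy)-2,2-dimethyl-8-(3-methylbut-2-enyl)-2H-chromene | CC(C)=CCc1c(OCOC)c(Br)c(OCOC)c2c1OC(C)(C)C=C2
F5 | step 4 | racemic 4-{[5,7-bis(methoxymethoxy)-2,2-dimethyl-8-(3-methylbut-2-enyl)-2H-chromen-6-yl](hydroxy)methyl}phenyl acetate | CC(C)=CCc1c(OCOC)c(C(O)c2ccc(OC(C)=O)cc2)c(OCOC)c2c1OC(C)(C)C=C2
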